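- At the reading time of 20 min the flask had been followed only to 10.0 min, so I had to carry its substrate curve forward.

all flasks: substrate 20 mM
- beta: partner 26 mM; the very flask that is asked about, followed so far
- flask: partner 26.0 mM; time 20 min

beta run (percent of the substrate charged)

| time / min | side product / % | intermediate B / % | substrate / % | intermediate A / % | target / % |
|---|---|---|---|---|---|
| 1.50 | 0.6 | 0 | 97.2 | 3.0 | 0.5 |
| 3.00 | 0.7 | 0 | 92.7 | 5.1 | 0.5 |
| 5.00 | 1.7 | 0 | 89.8 | 7.2 | 0.7 |
| 6.00 | 3.2 | 1.3 | 88.5 | 7.8 | 0.3 |
| 8.00 | 4.6 | 1.5 | 84.8 | 9.9 | 0 |
| 10.0 | 6.2 | 1.5 | 81.9 | 11.2 | 0.4 |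

(each reading ± 0.5 percentage points)

* where most of what was charged as substrate, at 20 min is found (side product / intermediate A / substrate / target / intermediate B)
* the largest share itself, whichever of these holds it, in percent of the substrate charged

- for target the idle adduct is counted in
- the analysis behind the earlier runs scatters by 0.5 percentage points, standard deviation
- candidate steps: partner + target <-> idle adduct; intermediate B -> target; intermediate A -> side product; substrate + partner <-> intermediate A; partner + intermediate A <-> intermediate B

- The bench rule is pseudo-first-order decay: substrate, as a fraction y of its charge, falls as exp(−k't), so k' = −ln(y)/t. The last reading, 81.9% at 10.0 min, gave k' = 0.0200 min⁻¹, which put substrate at 67.0% at 20 min.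
- The rule needs partner to stay near its charge, and a ratio of charges shows the border. I took one partner lost per substrate lost, so partner falls by 0.769 of its charge for each unit fraction of substrate lost. On the rule's own figure, the flask's partner was down by 25.3% at 20 min, which breaks its assumption.
- I therefore used the mean partner P̄, the charge less half of the partner lost, which was 24.2 mM over the run. The decay constant per mean partner, κ = k'/P̄, came to 0.825 L mol⁻¹ min⁻¹.
- With P̄ = 22.7 mM up to 20 min, taken from the first estimate, κ gave substrate 68.7% in the flask.
- The forecast named substrate at 70%, a little higher than my figure: “Substrate therefore remains by far the largest pool”.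
- The flask gave substrate at 70.0%.

    partner + target ⇌ idle adduct, settled at all times (K = 59.0 L mol⁻¹)
    intermediate B → target (k = 0.00150 s⁻¹)
    intermediate A → side product (k = 0.00140 s⁻¹)
    substrate + partner ⇌ intermediate A (K = 32.0 L mol⁻¹, k = 0.0160 L mol⁻¹ s⁻¹)
    partner + intermediate A ⇌ intermediate B (K = 130 L mol⁻¹, k = 0.0290 L mol⁻¹ s⁻¹)

- So at 20 min the flask still held mostly unreacted substrate, 1.3 percentage points above my κ figure, with side product next at 14.3%. A neighbour flask was charged with 65 mM of partner, which is 3.25 equiv, against 1.30 equivalents in the flask, with its other charge and its time as in the flask. The same κ, with P̄ = 58.4 mM, gave substrate 38.1% for the neighbour flask at 20 min. Substrate in the neighbour flask stood at 40.5%, which is 2.4 points above that figure.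

The numbers in the tables were computed on assumed constants, and the scatter is random.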